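## The problem

The target is an achiral, linear pentamer of oxygenated benzene rings (rings A to E in the order of the SMILES string), joined by four diaryl ether oxygens and carrying thirteen free phenolic hydroxyls. There is no stereocentre, so only constitution has to be controlled.

Ring numbering used here: ring A is a phloroglucinol whose C2 carries the ether oxygen. Ring B has the ring A oxygen at C1, the ring C oxygen at C6 and hydroxyls at C3 and C5. Ring C has the ring B oxygen at C1, the ring D oxygen at C4 and hydroxyls at C3 and C5. Ring D has the ring C oxygen at C1, the ring E oxygen at C6, hydroxyls at C3, C4 and C5, and its only hydrogen at C2. Ring E is a 3,4,5-trihydroxyphenyl ether.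

Each ether oxygen is bound on one side to a carbon flanked by two oxygen-bearing carbons (ring A C2, ring B C6, ring C C4, ring D C6). Every diaryl ether is therefore hindered and electron-rich, which is where aryl halide coupling is weakest.

The free polyphenol, above all the pyrogallol rings D and E, is oxidised readily by air in base. All hydroxyls therefore need one kind of protecting group that falls under neutral conditions in the last step.

On rings B, C and D the neighbouring ether oxygen sits ortho or para to the hindered ether carbon. A formyl group at that position can first activate a bromide for copper-mediated substitution and then become the next phenol oxygen by Baeyer–Villiger oxidation.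

Ring A has no such handle, but its six carbons map onto two acyclic pieces. C1, C2 and C3, with the ether oxygen on C2, are an aryloxymalonate; C4, C5 and C6 are the three central carbons of a 3-oxopentanedioate. The ring can therefore be closed around the ether carbon instead of being coupled to it.

## Retrosynthesis

**Target 27 back to diester 25.** The last operation cuts twelve benzyl–oxygen bonds (ten ethers, two esters) and two aryl–carboxyl bonds. Benzyl esters are chosen over methyl esters so that hydrogenolysis alone unmasks the diacid 26, a 2,4,6-trihydroxyisophthalic acid that decarboxylates on gentle warming. The neighbouring option, saponifying hindered, hydrogen-bonded methyl esters with hot alkali, would add a harsh step on the most valuable intermediate. The forward step only asks that the diaryl ethers survive hydrogenolysis.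

**Diester 25 back to malonate 21 and ketodiester 23 (key step).** Two C–C bonds of ring A are cut, each between a former malonate carbonyl carbon (C1, C3) and a ring CH carbon (C6, C4). This removes a whole ring and leaves the ring A ether carbon as the sp3 carbon of 21. The neighbouring cut, a fourth aryl coupling of phenol 18 with bromide 10, would repeat the weakest coupling of the route on its most encumbered phenol; it is kept as the fallback. The forward reaction must give C-acylation twice and cross-condensation in preference to self-condensation of 23.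

**Malonate 21 back to phenol 18 and bromomalonate 20.** The O–C(sp3) bond is cut; it should form by simple O-alkylation of a phenoxide. Bromide 20 comes from dibenzyl malonate 19 by bromination, and 23 from dimethyl 3-oxopentanedioate 22 by transesterification. Uniform benzyl esters make alkoxide exchange in the key step degenerate.

**Phenol 18 back to phenol 13 and bromoaldehyde 15.** The ring B C1 oxygen is traced to a formyl group (aldehyde 16), and the ring B C6–O bond is then cut. The formyl group of 15 is ortho to the bromide, so it activates the coupling and afterwards becomes the phenol that will carry ring A. Cutting on the ring C side instead would need an unactivated, electron-rich halide. Bromide 15 is one bromination away from 3,5-bis(benzyloxy)benzaldehyde 14.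

**Phenol 13 back to phenol 7 and bromoaldehyde 10.** By the same logic the ring C C1 oxygen comes from the formyl group of aldehyde 11, and the ring C C4–O bond is cut. This is the hardest ether: the bromide of 10 lies between two benzyloxy groups and phenol 7 has an ortho aryloxy group. The para formyl group of 10 is the only activation the structure allows. Bromide 10 is made from 4-bromo-3,5-dimethoxybenzaldehyde 8 through diol 9.

**Phenol 7 back to phenol 3 and bromoaldehyde 4.** The ring D C1 oxygen comes from the formyl group of aldehyde 5, and the ring D C6–O bond is cut. Both partners derive from 3,4,5-tris(benzyloxy)benzaldehyde 1: Baeyer–Villiger oxidation gives ring E phenol 3, and bromination gives ring D bromoaldehyde 4. The alternative direction (ring D phenol, ring E halide) would pair a doubly flanked phenol with an unactivated bromide.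

## Roads not taken

**Alternative 1: late double C–H borylation.** The cut removes the hydroxyl para to the ether oxygen on ring A and the ring B hydroxyl para to the ring C ether oxygen. This leaves A2, an undecamethyl ether with hydrogen at both positions. Forward, a sterically governed iridium-catalysed C–H borylation followed by oxidation of both C–B bonds in the same flask would give A1.

- Merits: the two C–H bonds concerned are the only ones in A2 with two hydrogen neighbours, so site selectivity should be high. Rings A and B would come from simpler, less oxygenated building blocks, and ring A needs no ring synthesis. In step count for rings A and B this road is probably shorter.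
- Weak points: A2 still needs all four hindered diaryl ethers, including the one at ring A. Benzyl ethers cannot be used because their own arene C–H bonds would be borylated, so eleven methyl ethers must be cleaved at the end by Lewis-acid demethylation. That is far rougher on a pyrogallol-rich polyether than hydrogenolysis. The double borylation must also go to completion at both sites of a large substrate.
- Against its shorter access to rings A and B, the chosen plan sets a benzyl-only, neutral endgame and a ring A ether carbon that is never the site of a coupling.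

**Alternative 2: squarate ring expansion for ring D.** The cut is the ring D C6–C1 bond. Forward, thermolysis of the racemic squarate-derived cyclobutenone A4 opens the four-membered ring to a dienylketene, which closes to the CD phenol A3 with its only free hydroxyl at ring D C6.

- Merits: all five oxygens of ring D are differentiated by construction, and the hydroxyl that must carry ring E is unmasked automatically. In this respect it is better than the chosen plan.
- Weak points: the target needs no differentiation within ring D, since all three of its hydroxyls are free. The hindered ring C oxygen bond must still be made, now as an aryl vinyl ether. Three kinds of protecting group lengthen the endgame. The free hydroxyl of A3 lies between two oxygens and must then be arylated by an unactivated ring E electrophile.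
- The chosen plan makes ring D from purchasable aldehyde 1 in one bromination and forms both of its ethers with formyl activation.

**Alternative 3: Dötz benzannulation of ring B on ring A.** Three C–C bonds of ring B are cut. Forward, the chromium carbene complex A6, the ring A ethynyl ether A7 and one carbonyl ligand combine to the AB phenol A5.

- Merits: like the chosen plan, it never makes the ring A ether by coupling to an arene, because the ether is carried in as an alkynyl ether. The benzannulation also places the new hydroxyl next to the aryloxy group, where ring C must go. This is an equally valid answer to the ring A problem.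
- Weak points: it needs stoichiometric chromium carbonyl chemistry and an ethynyl ether of a doubly flanked phenol. The regiochemistry rests on the behaviour of an oxygen-substituted alkyne. One ring B oxygen emerges as a methyl ether among benzyl ethers, so the final deprotection is mixed. The phenol of A5 is flanked on both sides, so the next coupling has the hindered partner as nucleophile towards a ring C electrophile without ortho activation.
- The chosen plan uses cheap, metal-free ring construction from 21 and 23, a single protecting group and a chain (E to B) in which every coupling is formyl-activated.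

Key step: step 15

## Route

Remark on the chemistry: the target has no stereocentre, so all structures are given without stereodescriptors; compounds 1, 8, 14, 19 and 22 are taken as purchasable.

Step 1
Reactants: 1 3,4,5-tris(benzyloxy)benzaldehyde
Product: 3 3,4,5-tris(benzyloxy)phenol, via aryl formate 2 (not isolated)
Conditions: mCPBA, CH2Cl2, 0 °C to rt; then K2CO3 (cat.), MeOH, rt
Reagents that add atoms: mCPBA (3-chloroperoxybenzoic acid), O=C(OO)c1cccc(Cl)c1
Why: Baeyer–Villiger oxidation in which the electron-rich aryl group (para benzyloxy) migrates in preference to hydrogen, giving the formate, which base-catalysed methanolysis cleaves to the ring E phenol; this is the standard way from 3,4,5-trialkoxybenzaldehydes to the corresponding phenols.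

Step 2
Reactants: 1 3,4,5-tris(benzyloxy)benzaldehyde
Product: 4 2-bromo-3,4,5-tris(benzyloxy)benzaldehyde
Conditions: NBS, DMF, rt, dark
Reagents that add atoms: N-bromosuccinimide, O=C1CCC(=O)N1Br
Why: Electrophilic aromatic bromination; the two equivalent free positions are ortho and para to benzyloxy groups, one equivalent of reagent should stop at the monobromide, and exclusion of light suppresses benzylic radical bromination.

Step 3
Reactants: 3 3,4,5-tris(benzyloxy)phenol; 4 2-bromo-3,4,5-tris(benzyloxy)benzaldehyde
Product: 5 3,4,5-tris(benzyloxy)-2-[3,4,5-tris(benzyloxy)phenoxy]benzaldehyde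
Conditions: CuI (cat.), N,N-dimethylglycine·HCl, Cs2CO3, 1,4-dioxane, 100 °C, Ar
Reagents that add atoms: none
Why: Ullmann diaryl ether condensation; the ortho formyl group makes the bromide electron-poor and assists its activation at copper, the phenol has no ortho substituent, and the non-enolisable aldehyde tolerates carbonate.

Step 4
Reactants: 5 3,4,5-tris(benzyloxy)-2-[3,4,5-tris(benzyloxy)phenoxy]benzaldehyde
Product: 7 3,4,5-tris(benzyloxy)-2-[3,4,5-tris(benzyloxy)phenoxy]phenol, via aryl formate 6 (not isolated)
Conditions: mCPBA, CH2Cl2, 0 °C to rt; then K2CO3 (cat.), MeOH/THF, rt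
Reagents that add atoms: mCPBA (3-chloroperoxybenzoic acid), O=C(OO)c1cccc(Cl)c1
Why: Baeyer–Villiger oxidation; the ortho aryloxy and para benzyloxy donors secure aryl migration, and methanolysis of the formate frees the ring D C1 hydroxyl.

Step 5
Reactants: 8 4-bromo-3,5-dimethoxybenzaldehyde
Product: 9 4-bromo-3,5-dihydroxybenzaldehyde
Conditions: BBr3, CH2Cl2, −78 °C to rt; then H2O
Reagents that add atoms: none
Why: Lewis-acid cleavage of aryl methyl ethers; the aryl bromide is inert and the aldehyde is returned on aqueous work-up.

Step 6
Reactants: 9 4-bromo-3,5-dihydroxybenzaldehyde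
Product: 10 3,5-bis(benzyloxy)-4-bromobenzaldehyde
Conditions: BnBr, K2CO3, DMF, 50 °C
Reagents that add atoms: benzyl bromide, BrCc1ccccc1
Why: Williamson ether synthesis on both phenols; no other nucleophilic site is present.

Step 7
Reactants: 7 3,4,5-tris(benzyloxy)-2-[3,4,5-tris(benzyloxy)phenoxy]phenol; 10 3,5-bis(benzyloxy)-4-bromobenzaldehyde
Product: 11 3,5-bis(benzyloxy)-4-{3,4,5-tris(benzyloxy)-2-[3,4,5-tris(benzyloxy)phenoxy]phenoxy}benzaldehyde
Conditions: CuI (cat.), picolinic acid, K3PO4, DMSO, 100 °C, Ar
Reagents that add atoms: none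
Why: Ullmann-type C–O coupling under the picolinate-ligated copper conditions that are used when both partners carry ortho substituents; the para formyl group makes the doubly flanked bromide electron-poor, and only 10 carries a halide, so no homocoupling of the phenol partner is possible.

Step 8
Reactants: 11 3,5-bis(benzyloxy)-4-{3,4,5-tris(benzyloxy)-2-[3,4,5-tris(benzyloxy)phenoxy]phenoxy}benzaldehyde
Product: 13 3,5-bis(benzyloxy)-4-{3,4,5-tris(benzyloxy)-2-[3,4,5-tris(benzyloxy)phenoxy]phenoxy}phenol, via aryl formate 12 (not isolated)
Conditions: mCPBA, CH2Cl2, 0 °C to rt; then K2CO3 (cat.), MeOH/THF, rt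
Reagents that add atoms: mCPBA (3-chloroperoxybenzoic acid), O=C(OO)c1cccc(Cl)c1
Why: Baeyer–Villiger oxidation of a 3,4,5-trioxygenated benzaldehyde, the same substitution type as in step 1; the para aryloxy group drives aryl migration and the formate is cleaved by methanolysis.

Step 9
Reactants: 14 3,5-bis(benzyloxy)benzaldehyde
Product: 15 3,5-bis(benzyloxy)-2-bromobenzaldehyde
Conditions: NBS, DMF, 0 °C to rt, dark
Reagents that add atoms: N-bromosuccinimide, O=C1CCC(=O)N1Br
Why: Electrophilic bromination of a 3,5-dialkoxybenzaldehyde, which is known to go to C2 (ortho to one alkoxy group and para to the other) in preference to the more crowded C4 between the two ethers.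

Step 10
Reactants: 13 3,5-bis(benzyloxy)-4-{3,4,5-tris(benzyloxy)-2-[3,4,5-tris(benzyloxy)phenoxy]phenoxy}phenol; 15 3,5-bis(benzyloxy)-2-bromobenzaldehyde
Product: 16 3,5-bis(benzyloxy)-2-[3,5-bis(benzyloxy)-4-{3,4,5-tris(benzyloxy)-2-[3,4,5-tris(benzyloxy)phenoxy]phenoxy}phenoxy]benzaldehyde
Conditions: CuI (cat.), N,N-dimethylglycine·HCl, Cs2CO3, 1,4-dioxane, 100 °C, Ar
Reagents that add atoms: none
Why: Ullmann diaryl ether condensation of the same type as step 3: an ortho-formyl bromide and a phenol whose hydroxyl has two hydrogen neighbours.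

Step 11
Reactants: 16 3,5-bis(benzyloxy)-2-[3,5-bis(benzyloxy)-4-{3,4,5-tris(benzyloxy)-2-[3,4,5-tris(benzyloxy)phenoxy]phenoxy}phenoxy]benzaldehyde
Product: 18 3,5-bis(benzyloxy)-2-[3,5-bis(benzyloxy)-4-{3,4,5-tris(benzyloxy)-2-[3,4,5-tris(benzyloxy)phenoxy]phenoxy}phenoxy]phenol, via aryl formate 17 (not isolated)
Conditions: mCPBA, CH2Cl2, 0 °C to rt; then K2CO3 (cat.), MeOH/THF, rt
Reagents that add atoms: mCPBA (3-chloroperoxybenzoic acid), O=C(OO)c1cccc(Cl)c1
Why: Baeyer–Villiger oxidation of a 2-aryloxybenzaldehyde, a substrate class in which the ortho oxygen donor directs aryl migration; benzyl and diaryl ethers are inert to the peracid at this temperature.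

Step 12
Reactants: 19 dibenzyl malonate
Product: 20 dibenzyl 2-bromomalonate
Conditions: Br2, CH2Cl2, 0 °C to rt
Reagents that add atoms: bromine, BrBr
Why: Bromination of an active methylene through its enol, as in the standard preparation of dialkyl bromomalonates; one equivalent of bromine limits dibromination.

Step 13
Reactants: 18 the BCDE phenol of step 11; 20 dibenzyl 2-bromomalonate
Product: 21 dibenzyl 2-(aryloxy)malonate in which the aryl group is that of phenol 18
Conditions: K2CO3, acetone, rt to 40 °C
Reagents that add atoms: none
Why: Williamson-type SN2 O-alkylation of the phenoxide by the doubly activated bromide, the usual access to aryloxymalonates; a small excess of 20 and mild base limit further reaction of the acidic product.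

Step 14
Reactants: 22 dimethyl 3-oxopentanedioate
Product: 23 dibenzyl 3-oxopentanedioate
Conditions: BnOH, DMAP (cat.), toluene, reflux, removal of MeOH
Reagents that add atoms: benzyl alcohol, OCc1ccccc1
Why: Transesterification of a β-keto ester, which proceeds readily under DMAP catalysis when methanol is removed; both esters of 22 are β-keto esters.

Step 15
Reactants: 21 dibenzyl 2-(aryloxy)malonate (aryl as in 18); 23 dibenzyl 3-oxopentanedioate
Product: 25 dibenzyl 5-(aryloxy)-2,4,6-trihydroxyisophthalate (aryl as in 18), via open-chain Claisen adduct 24 (not isolated)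
Conditions: 23 (excess), NaH (1 equiv per 23), THF, 0 °C; add 21, toluene, 110 °C; then aq. HCl
Reagents that add atoms: none
Why: The sodium enolate of 23 attacks one ester carbonyl of malonate 21, which stays partly un-ionised through proton exchange, and expels benzyloxide in an intermolecular Claisen condensation that gives the open-chain adduct 24; the remaining methylene of 24 between ketone and ester then attacks the second malonate ester in a 6-(enolexo)-exo-trig Dieckmann-type closure that forms the second C–C bond and ring A. Loss of the second benzyloxide and threefold enolisation give the aromatic phloroglucinol, whose hydrogen-bonded phenoxide salt is the thermodynamic sink that pulls the reversible Claisen steps forward; acidification releases 25. The closest known reaction type is the classical sodium- or alkoxide-mediated condensation of malonic esters with 3-oxopentanedioic esters to phloroglucinol dicarboxylates, the laboratory counterpart of polyketide Claisen cyclisation, and the aryloxy group on the malonate carbon is a spectator that ends on C2 of ring A. No stereocentre is formed. The step needs C-acylation over O-acylation and cross-condensation over self-condensation of 23: O-acylated pyranones are reopened by benzyloxide under the equilibrating conditions while only the carbocycle can aromatise, the ester on each nucleophilic carbon of 23 keeps that carbon its most acidic site, and 23 is used in excess with base limited to its own ionisation so that 21 remains electrophilic. Uniform benzyl esters make any alkoxide exchange degenerate.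

Step 16
Reactants: 25 dibenzyl 5-(aryloxy)-2,4,6-trihydroxyisophthalate (aryl as in 18)
Product: 27 the target CNP0243665.0, via polyphenolic diacid 26 (not isolated)
Conditions: H2 (1 atm), Pd(OH)2/C, THF/MeOH, rt; filter under Ar; then H2O, 80 °C, Ar
Reagents that add atoms: none
Why: Hydrogenolysis removes the ten benzyl ethers and two benzyl esters without touching the diaryl ether bonds; the resulting 2,4,6-trihydroxyisophthalic acid decarboxylates twice on warming through ipso protonation of the electron-rich ring, so the free polyphenol is formed under neutral, oxygen-free conditions.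

## Compound list

1 | 3,4,5-tris(benzyloxy)benzaldehyde | O=Cc1cc(OCc2ccccc2)c(OCc2ccccc2)c(OCc2ccccc2)c1 | starting material
2 | 3,4,5-tris(benzyloxy)phenyl formate | O=COc1cc(OCc2ccccc2)c(OCc2ccccc2)c(OCc2ccccc2)c1 | intermediate
3 | 3,4,5-tris(benzyloxy)phenol (ring E) | Oc1cc(OCc2ccccc2)c(OCc2ccccc2)c(OCc2ccccc2)c1 | intermediate
4 | 2-bromo-3,4,5-tris(benzyloxy)benzaldehyde (ring D) | O=Cc1cc(OCc2ccccc2)c(OCc2ccccc2)c(OCc2ccccc2)c1Br | intermediate
5 | 3,4,5-tris(benzyloxy)-2-[3,4,5-tris(benzyloxy)phenoxy]benzaldehyde | O=Cc1cc(OCc2ccccc2)c(OCc2ccccc2)c(OCc2ccccc2)c1Oc1cc(OCc2ccccc2)c(OCc2ccccc2)c(OCc2ccccc2)c1 | intermediate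
6 | 3,4,5-tris(benzyloxy)-2-[3,4,5-tris(benzyloxy)phenoxy]phenyl formate | O=COc1cc(OCc2ccccc2)c(OCc2ccccc2)c(OCc2ccccc2)c1Oc1cc(OCc2ccccc2)c(OCc2ccccc2)c(OCc2ccccc2)c1 | intermediate
7 | 3,4,5-tris(benzyloxy)-2-[3,4,5-tris(benzyloxy)phenoxy]phenol (DE phenol) | Oc1cc(OCc2ccccc2)c(OCc2ccccc2)c(OCc2ccccc2)c1Oc1cc(OCc2ccccc2)c(OCc2ccccc2)c(OCc2ccccc2)c1 | intermediate
8 | 4-bromo-3,5-dimethoxybenzaldehyde | COc1cc(C=O)cc(OC)c1Br | starting material
9 | 4-bromo-3,5-dihydroxybenzaldehyde | Oc1cc(C=O)cc(O)c1Br | intermediate
10 | 3,5-bis(benzyloxy)-4-bromobenzaldehyde (ring C) | O=Cc1cc(OCc2ccccc2)c(Br)c(OCc2ccccc2)c1 | intermediate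
11 | 3,5-bis(benzyloxy)-4-{3,4,5-tris(benzyloxy)-2-[3,4,5-tris(benzyloxy)phenoxy]phenoxy}benzaldehyde (CDE aldehyde) | O=Cc1cc(OCc2ccccc2)c(Oc2cc(OCc3ccccc3)c(OCc3ccccc3)c(OCc3ccccc3)c2Oc2cc(OCc3ccccc3)c(OCc3ccccc3)c(OCc3ccccc3)c2)c(OCc2ccccc2)c1 | intermediate
12 | formate ester of CDE phenol 13 | O=COc1cc(OCc2ccccc2)c(Oc2cc(OCc3ccccc3)c(OCc3ccccc3)c(OCc3ccccc3)c2Oc2cc(OCc3ccccc3)c(OCc3ccccc3)c(OCc3ccccc3)c2)c(OCc2ccccc2)c1 | intermediate
13 | 3,5-bis(benzyloxy)-4-{3,4,5-tris(benzyloxy)-2-[3,4,5-tris(benzyloxy)phenoxy]phenoxy}phenol (CDE phenol) | Oc1cc(OCc2ccccc2)c(Oc2cc(OCc3ccccc3)c(OCc3ccccc3)c(OCc3ccccc3)c2Oc2cc(OCc3ccccc3)c(OCc3ccccc3)c(OCc3ccccc3)c2)c(OCc2ccccc2)c1 | intermediate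
14 | 3,5-bis(benzyloxy)benzaldehyde | O=Cc1cc(OCc2ccccc2)cc(OCc2ccccc2)c1 | starting material
15 | 3,5-bis(benzyloxy)-2-bromobenzaldehyde (ring B) | O=Cc1cc(OCc2ccccc2)cc(OCc2ccccc2)c1Br | intermediate
16 | 3,5-bis(benzyloxy)-2-[3,5-bis(benzyloxy)-4-{3,4,5-tris(benzyloxy)-2-[3,4,5-tris(benzyloxy)phenoxy]phenoxy}phenoxy]benzaldehyde (BCDE aldehyde) | O=Cc1cc(OCc2ccccc2)cc(OCc2ccccc2)c1Oc1cc(OCc2ccccc2)c(Oc2cc(OCc3ccccc3)c(OCc3ccccc3)c(OCc3ccccc3)c2Oc2cc(OCc3ccccc3)c(OCc3ccccc3)c(OCc3ccccc3)c2)c(OCc2ccccc2)c1 | intermediate
17 | formate ester of BCDE phenol 18 | O=COc1cc(OCc2ccccc2)cc(OCc2ccccc2)c1Oc1cc(OCc2ccccc2)c(Oc2cc(OCc3ccccc3)c(OCc3ccccc3)c(OCc3ccccc3)c2Oc2cc(OCc3ccccc3)c(OCc3ccccc3)c(OCc3ccccc3)c2)c(OCc2ccccc2)c1 | intermediate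
18 | 3,5-bis(benzyloxy)-2-[3,5-bis(benzyloxy)-4-{3,4,5-tris(benzyloxy)-2-[3,4,5-tris(benzyloxy)phenoxy]phenoxy}phenoxy]phenol (BCDE phenol) | Oc1cc(OCc2ccccc2)cc(OCc2ccccc2)c1Oc1cc(OCc2ccccc2)c(Oc2cc(OCc3ccccc3)c(OCc3ccccc3)c(OCc3ccccc3)c2Oc2cc(OCc3ccccc3)c(OCc3ccccc3)c(OCc3ccccc3)c2)c(OCc2ccccc2)c1 | intermediate
19 | dibenzyl malonate | O=C(CC(=O)OCc1ccccc1)OCc1ccccc1 | starting material
20 | dibenzyl 2-bromomalonate | O=C(OCc1ccccc1)C(Br)C(=O)OCc1ccccc1 | intermediate
21 | dibenzyl 2-(aryloxy)malonate, aryl = aryl group of phenol 18 | O=C(OCc1ccccc1)C(Oc1cc(OCc2ccccc2)cc(OCc2ccccc2)c1Oc1cc(OCc2ccccc2)c(Oc2cc(OCc3ccccc3)c(OCc3ccccc3)c(OCc3ccccc3)c2Oc2cc(OCc3ccccc3)c(OCc3ccccc3)c(OCc3ccccc3)c2)c(OCc2ccccc2)c1)C(=O)OCc1ccccc1 | intermediate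
22 | dimethyl 3-oxopentanedioate | COC(=O)CC(=O)CC(=O)OC | starting material
23 | dibenzyl 3-oxopentanedioate | O=C(CC(=O)OCc1ccccc1)CC(=O)OCc1ccccc1 | intermediate
24 | dibenzyl 2-(aryloxy)-4-[(benzyloxy)carbonyl]-3,5-dioxoheptanedioate, aryl as in 18 (open-chain Claisen adduct, configuration undefined and enolisable) | O=C(OCc1ccccc1)C(Oc1cc(OCc2ccccc2)cc(OCc2ccccc2)c1Oc1cc(OCc2ccccc2)c(Oc2cc(OCc3ccccc3)c(OCc3ccccc3)c(OCc3ccccc3)c2Oc2cc(OCc3ccccc3)c(OCc3ccccc3)c(OCc3ccccc3)c2)c(OCc2ccccc2)c1)C(=O)C(C(=O)OCc1ccccc1)C(=O)CC(=O)OCc1ccccc1 | intermediate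
25 | dibenzyl 5-(aryloxy)-2,4,6-trihydroxyisophthalate, aryl as in 18 | O=C(OCc1ccccc1)c1c(O)c(C(=O)OCc2ccccc2)c(O)c(Oc2cc(OCc3ccccc3)cc(OCc3ccccc3)c2Oc2cc(OCc3ccccc3)c(Oc3cc(OCc4ccccc4)c(OCc4ccccc4)c(OCc4ccccc4)c3Oc3cc(OCc4ccccc4)c(OCc4ccccc4)c(OCc4ccccc4)c3)c(OCc3ccccc3)c2)c1O | intermediate
26 | 2,4,6-trihydroxy-5-(aryloxy)isophthalic acid with all ten benzyl ethers of the aryl group cleaved to hydroxyls | OC(=O)c1c(O)c(C(=O)O)c(O)c(Oc2cc(O)cc(O)c2Oc2cc(O)c(Oc3cc(O)c(O)c(O)c3Oc3cc(O)c(O)c(O)c3)c(O)c2)c1O | intermediate
27 | CNP0243665.0: 2-[2-{4-[2-(3,4,5-trihydroxyphenoxy)-3,4,5-trihydroxyphenoxy]-3,5-dihydroxyphenoxy}-3,5-dihydroxyphenoxy]benzene-1,3,5-triol | Oc1cc(O)c(Oc2cc(O)cc(O)c2Oc2cc(O)c(Oc3cc(O)c(O)c(O)c3Oc3cc(O)c(O)c(O)c3)c(O)c2)c(O)c1 | target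

## Step count and risk

Total: 16 steps. Longest linear sequence: 10 steps (steps 1, 3, 4, 7, 8, 10, 11, 13, 15, 16, from aldehyde 1 to target 27).

**Step 15 (key step).**
- What may go wrong: malonate 21 may sit as its unreactive enolate while 23 condenses with itself through aldol and Claisen pathways. The first acylation may also stall at an O-acylated pyranone that does not reopen, or benzyloxide may strip a benzyloxycarbonyl group from 21 by retro-Claisen cleavage.
- Fallback: ring A is brought in as a preformed arene. It sets out from phenol 18, which would be coupled with bromide 10 under the copper–picolinate conditions of step 7 to give 3,5-bis(benzyloxy)-4-(aryloxy)benzaldehyde F1 (aryl as in 18). Baeyer–Villiger oxidation as in step 11 would give 3,5-bis(benzyloxy)-4-(aryloxy)phenyl formate F2, and methanolysis 3,5-bis(benzyloxy)-4-(aryloxy)phenol F3. Hydrogenolysis of its twelve benzyl ethers under the conditions of step 16 comes back to the route at target 27.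

**Step 7.**
- What may go wrong: C–O bond formation at the bromide flanked by two benzyloxy groups may be slow against a phenol with an ortho aryloxy group. Reductive debromination of 10 and oxidative degradation of the electron-rich phenoxide at copper could then take over.
- Fallback: the copper-mediated substitution is replaced by ligand coupling at trivalent iodine. It sets out from bromide 10, which would be converted by copper-catalysed halogen exchange (CuI, NaI, a 1,2-diamine ligand, dioxane) into 3,5-bis(benzyloxy)-4-iodobenzaldehyde F4. Oxidation with mCPBA and TsOH in the presence of 1,3,5-trimethoxybenzene would give [2,6-bis(benzyloxy)-4-formylphenyl](2,4,6-trimethoxyphenyl)iodonium tosylate F5. The potassium phenoxide of 7 (t-BuOK, THF) would attack iodine and the less electron-rich, formyl-bearing aryl group would be transferred without metal, coming back to the route at aldehyde 11.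

**Step 13.**
- What may go wrong: bromine transfer from 20 to the very electron-rich phenoxide (ring bromination in place of O-alkylation), or further bromination or alkylation of the acidic product 21.
- Fallback: the SN2 reaction is replaced by carbene O–H insertion. Dibenzyl malonate 19 would be converted by Regitz diazo transfer (4-acetamidobenzenesulfonyl azide, Et3N) into dibenzyl 2-diazomalonate F6. Decomposition of F6 with Rh2(OAc)4 in the presence of phenol 18 would insert the carbene into the O–H bond, coming back to the route at malonate 21.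

**Step 16.**
- What may go wrong: hydrogenolysis of twelve benzyl groups may stall through catalyst poisoning or precipitation of partly deprotected material. The pyrogallol rings may be oxidised by air during filtration, or decarboxylation may remain incomplete.
- Fallback: non-reductive debenzylation. Diester 25 would be treated with BCl3 and pentamethylbenzene as cation scavenger in CH2Cl2 at −78 °C, which cleaves benzyl ethers and benzyl esters alike. A methanol quench and warming in water would take diacid 26 on to target 27. No new compound is made.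

## Further compounds

F1 | step 15 | 3,5-bis(benzyloxy)-4-(aryloxy)benzaldehyde, aryl = aryl group of phenol 18 | O=Cc1cc(OCc2ccccc2)c(Oc2cc(OCc3ccccc3)cc(OCc3ccccc3)c2Oc2cc(OCc3ccccc3)c(Oc3cc(OCc4ccccc4)c(OCc4ccccc4)c(OCc4ccccc4)c3Oc3cc(OCc4ccccc4)c(OCc4ccccc4)c(OCc4ccccc4)c3)c(OCc3ccccc3)c2)c(OCc2ccccc2)c1
F2 | step 15 | 3,5-bis(benzyloxy)-4-(aryloxy)phenyl formate, aryl as in 18 | O=COc1cc(OCc2ccccc2)c(Oc2cc(OCc3ccccc3)cc(OCc3ccccc3)c2Oc2cc(OCc3ccccc3)c(Oc3cc(OCc4ccccc4)c(OCc4ccccc4)c(OCc4ccccc4)c3Oc3cc(OCc4ccccc4)c(OCc4ccccc4)c(OCc4ccccc4)c3)c(OCc3ccccc3)c2)c(OCc2ccccc2)c1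
F3 | step 15 | 3,5-bis(benzyloxy)-4-(aryloxy)phenol, aryl as in 18 | Oc1cc(OCc2ccccc2)c(Oc2cc(OCc3ccccc3)cc(OCc3ccccc3)c2Oc2cc(OCc3ccccc3)c(Oc3cc(OCc4ccccc4)c(OCc4ccccc4)c(OCc4ccccc4)c3Oc3cc(OCc4ccccc4)c(OCc4ccccc4)c(OCc4ccccc4)c3)c(OCc3ccccc3)c2)c(OCc2ccccc2)c1
F4 | step 7 | 3,5-bis(benzyloxy)-4-iodobenzaldehyde | O=Cc1cc(OCc2ccccc2)c(I)c(OCc2ccccc2)c1
F5 | step 7 | [2,6-bis(benzyloxy)-4-formylphenyl](2,4,6-trimethoxyphenyl)iodonium 4-methylbenzenesulfonate | COc1cc(OC)c([I+]c2c(OCc3ccccc3)cc(C=O)cc2OCc2ccccc2)c(OC)c1.Cc1ccc(S(=O)(=O)[O-])cc1
F6 | step 13 | dibenzyl 2-diazomalonate | [N-]=[N+]=C(C(=O)OCc1ccccc1)C(=O)OCc1ccccc1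
F0 | step 16 | none | none
A1 | alternative 1 | undecamethyl ether of the target with free hydroxyls para to the ether oxygen on ring A and para to the ring C ether oxygen on ring B | COc1cc(O)cc(OC)c1Oc1cc(O)cc(OC)c1Oc1cc(OC)c(Oc2cc(OC)c(OC)c(OC)c2Oc2cc(OC)c(OC)c(OC)c2)c(OC)c1
A2 | alternative 1 | the same undecamethyl ether with hydrogen in place of those two hydroxyls | COc1cccc(OC)c1Oc1cccc(OC)c1Oc1cc(OC)c(Oc2cc(OC)c(OC)c(OC)c2Oc2cc(OC)c(OC)c(OC)c2)c(OC)c1
A3 | alternative 2 | 5,6-bis(benzyloxy)-2-[2,6-bis(benzyloxy)-4-(triisopropylsilyloxy)phenoxy]-4-(methoxymethoxy)phenol | Oc1c(OCc2ccccc2)c(OCc2ccccc2)c(OCOC)cc1Oc1c(OCc2ccccc2)cc(O[Si](C(C)C)(C(C)C)C(C)C)cc1OCc1ccccc1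
A4 | alternative 2 | racemic 2,3-bis(benzyloxy)-4-(methoxymethoxy)-4-[(Z)-2-{2,6-bis(benzyloxy)-4-(triisopropylsilyloxy)phenoxy}ethenyl]cyclobut-2-en-1-one | O=C1C(OCc2ccccc2)=C(OCc2ccccc2)C1(OCOC)/C=C\Oc1c(OCc2ccccc2)cc(O[Si](C(C)C)(C(C)C)C(C)C)cc1OCc1ccccc1
A5 | alternative 3 | 2-(benzyloxy)-4-methoxy-6-[2,4,6-tris(benzyloxy)phenoxy]phenol | COc1cc(OCc2ccccc2)c(O)c(Oc2c(OCc3ccccc3)cc(OCc3ccccc3)cc2OCc2ccccc2)c1
A6 | alternative 3 | pentacarbonyl[(2E)-3-(benzyloxy)-1-methoxyprop-2-en-1-ylidene]chromium | COC(/C=C/OCc1ccccc1)=[Cr](=C=O)(=C=O)(=C=O)(=C=O)=C=O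
A7 | alternative 3 | 1,3,5-tris(benzyloxy)-2-(ethynyloxy)benzene | C#COc1c(OCc2ccccc2)cc(OCc2ccccc2)cc1OCc1ccccc1
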